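The C9–C15 segment of the 19-membered ansa lactam (methyl-bearing C10 and C14, erythro methoxy carbons C11 and C12, aryl carbinol C15) is folded into a 1-aryl-3,7-dimethylcyclohepta-1,4-diene whose C9=C15 bond is cut later. A single Cope rearrangement of a cis-divinylcyclopropane forms C13–C14, closes that seven-membered ring and sets C14 relative to C10; the ring then directs osmylation of C11=C12 before ozonolysis reopens it. The precursor is a cyclopropane C9–C10–C11 with a vinyl group on C11, a cis (Z)-1-(2,5-dimethoxy-3-nitrophenyl)propenyl group on C9 and a trans methyl on C10, released by methylenation of its aldehyde.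

Key step: step 8

Assumption: carbons are numbered C1 (amide carbonyl) to C15 (benzylic carbon); 1, 3, 6, 9 and 23 are taken as purchasable, and the dioxaborolane ligand of step 6 is taken to select the alkene face through the allylic alcohol alone, whatever the alkene geometry.

Step 1
Reactants: 1 2-bromo-4-methoxy-6-nitrophenol
Product: 2 1-bromo-2,5-dimethoxy-3-nitrobenzene
Conditions: MeI, K2CO3, DMF, 50 °C
Reagents that add atoms: iodomethane, CI
Why: Williamson O-methylation of the acidic ortho-nitrophenol should be clean because the phenoxide is the only nucleophilic site.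

Step 2
Reactants: 2 1-bromo-2,5-dimethoxy-3-nitrobenzene; 3 propyne
Product: 4 2,5-dimethoxy-1-nitro-3-(prop-1-yn-1-yl)benzene
Conditions: propyne (excess), PdCl2(PPh3)2 (cat.), CuI (cat.), Et3N, DMF, sealed vessel, 50 °C
Reagents that add atoms: none
Why: Sonogashira coupling of the nitro-activated aryl bromide with propyne should install the future C14–C15 unit and its methyl group in one operation.

Step 3
Reactants: 4 2,5-dimethoxy-1-nitro-3-(prop-1-yn-1-yl)benzene
Product: 5 tributyl[(1E)-1-(2,5-dimethoxy-3-nitrophenyl)prop-1-en-1-yl]stannane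
Conditions: n-Bu3SnH (slow addition), PdCl2(PPh3)2 (cat.), THF, 0 °C to rt
Reagents that add atoms: tributylstannane, CCCC[SnH](CCCC)CCCC
Why: Palladium-catalysed hydrostannation adds H and Sn syn and, with an ortho-substituted aryl alkyne, should place tin on the aryl-bearing carbon (C15), so that the C14 methyl lies cis to the arene and trans to tin.

Step 4
Reactants: 6 ethyl (2Z)-3-iodoprop-2-enoate
Product: 7 (2Z)-3-iodoprop-2-en-1-ol
Conditions: i-Bu2AlH, CH2Cl2, −78 to 0 °C; Rochelle salt work-up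
Reagents that add atoms: none
Why: Hydride reduction of the ester to the allylic alcohol at low temperature should leave the vinyl iodide and its Z geometry untouched.

Step 5
Reactants: 5 tributyl[(1E)-1-(2,5-dimethoxy-3-nitrophenyl)prop-1-en-1-yl]stannane; 7 (2Z)-3-iodoprop-2-en-1-ol
Product: 8 (2Z,4Z)-4-(2,5-dimethoxy-3-nitrophenyl)hexa-2,4-dien-1-ol
Conditions: Pd(PPh3)4 (cat.), CuI, CsF, DMF, rt to 40 °C, dark
Reagents that add atoms: none
Why: Stille coupling promoted by CuI and fluoride should join the hindered 1-aryl vinylstannane and the Z-vinyl iodide (C9–C15 bond) with retention at both sp2 carbons, giving the Z,Z-diene.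

Step 6
Reactants: 8 (2Z,4Z)-4-(2,5-dimethoxy-3-nitrophenyl)hexa-2,4-dien-1-ol; 9 1,1-diiodoethane
Product: 10 {(1R,2S,3S)-2-[(1Z)-1-(2,5-dimethoxy-3-nitrophenyl)prop-1-en-1-yl]-3-methylcyclopropyl}methanol
Conditions: Et2Zn, CH3CHI2, (4S,5S)-2-butyl-N,N,N′,N′-tetramethyl-1,3,2-dioxaborolane-4,5-dicarboxamide (1.2 equiv), CH2Cl2, −40 to 0 °C
Reagents that add atoms: none
Why: Charette asymmetric Simmons–Smith cyclopropanation with the 1-iodoethylzinc carbenoid is directed by the zinc alkoxide–dioxaborolane complex to the allylic C9=C11 alkene only, adds syn so that CH2OH and the arylpropenyl group stay cis, places the C10 methyl anti to both, and the (S,S)-ligand should select the face that fixes C9, C10 and C11 as drawn.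

Step 7
Reactants: 10 {(1R,2S,3S)-2-[(1Z)-1-(2,5-dimethoxy-3-nitrophenyl)prop-1-en-1-yl]-3-methylcyclopropyl}methanol
Product: 11 (1R,2S,3S)-2-[(1Z)-1-(2,5-dimethoxy-3-nitrophenyl)prop-1-en-1-yl]-3-methylcyclopropane-1-carbaldehyde
Conditions: Dess–Martin periodinane, NaHCO3, CH2Cl2, 0 °C; short silica plug, used at once
Reagents that add atoms: none
Why: Buffered Dess–Martin oxidation gives the aldehyde under near-neutral conditions, and immediate use limits epimerisation at C11 and the reversible retro-Claisen isomerisation open to a cis-2-alkenylcyclopropanecarbaldehyde.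

Step 8
Reactants: 11 (1R,2S,3S)-2-[(1Z)-1-(2,5-dimethoxy-3-nitrophenyl)prop-1-en-1-yl]-3-methylcyclopropane-1-carbaldehyde
Product: 13 1-[(3R,7S)-3,7-dimethylcyclohepta-1,4-dien-1-yl]-2,5-dimethoxy-3-nitrobenzene, via cis-divinylcyclopropane 12 (not isolated)
Conditions: Ph3PCH3Br, KN(SiMe3)2, THF, 0 °C; add 11 at −78 °C, warm to rt, then 40 °C until 12 is consumed
Reagents that add atoms: methyltriphenylphosphonium bromide, C[P+](c1ccccc1)(c1ccccc1)c1ccccc1.[Br-]
Why: Wittig methylenation at low temperature turns the formyl group into the C12=C13 vinyl group before the cis aldehyde can epimerise, and the resulting cis-divinylcyclopropane 12 then undergoes a concerted [3,3] sigmatropic shift driven by release of three-ring strain. The closest known reaction type is the thermal rearrangement of cis-1,2-dialkenylcyclopropanes to cyclohepta-1,4-dienes, which proceeds at or near ambient temperature when no substituent on an alkene terminus is cis to the ring. The seven-membered ring C9–C10–C11–C12–C13–C14–C15 closes by σ-bond formation between the alkene termini C13 and C14 while C9–C11 breaks, a pericyclic ring expansion through a six-centre boat array with both alkenyl groups folded over the cyclopropane, not an ionic exo or endo closure. The new stereocentre C14 is controlled by the Z geometry of the arylpropenyl group (methyl trans to the ring, hence exo in the boat) together with the C10 configuration, whose methyl is trans to both alkenyl groups and likewise exo, so the two methyls should emerge cis with C14 in the S configuration. The step needs the cis relation of the alkenyl groups and hydrogen as the only substituent pointing into the boat at C10 and C14; these are secured by the Z alkene of step 5, the syn-specific cyclopropanation of step 6 and the trans C10 methyl, which also excludes a competing retro-ene hydrogen shift.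

Step 9
Reactants: 13 1-[(3R,7S)-3,7-dimethylcyclohepta-1,4-dien-1-yl]-2,5-dimethoxy-3-nitrobenzene
Product: 14 (1S,2R,3S,6S)-5-(2,5-dimethoxy-3-nitrophenyl)-3,6-dimethylcyclohept-4-ene-1,2-diol
Conditions: OsO4 (cat.), 4-methylmorpholine N-oxide, acetone/H2O, 0 °C; Na2SO3 quench
Reagents that add atoms: 4-methylmorpholine N-oxide, C[N+]1([O-])CCOCC1; water, O
Why: Catalytic osmium tetroxide syn-dihydroxylation should take the cis-disubstituted C11=C12 alkene in preference to the trisubstituted C9=C15 alkene, which is flanked by two branched carbons and a twisted electron-poor arene, and should add from the ring face opposite the two cis methyl groups, setting C11 (R) and C12 (S).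

Step 10
Reactants: 14 (1S,2R,3S,6S)-5-(2,5-dimethoxy-3-nitrophenyl)-3,6-dimethylcyclohept-4-ene-1,2-diol
Product: 15 1-[(3S,4R,5S,7S)-4,5-dimethoxy-3,7-dimethylcyclohept-1-en-1-yl]-2,5-dimethoxy-3-nitrobenzene
Conditions: NaH, MeI, THF/DMF, 0 °C to rt
Reagents that add atoms: iodomethane, CI
Why: Double Williamson etherification of the cis-diol should give both methyl ethers, as no other acidic or electrophilic site competes.

Step 11
Reactants: 15 1-[(3S,4R,5S,7S)-4,5-dimethoxy-3,7-dimethylcyclohept-1-en-1-yl]-2,5-dimethoxy-3-nitrobenzene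
Product: 17 (2R,3R,4S,6S)-7-(2,5-dimethoxy-3-nitrophenyl)-3,4-dimethoxy-2,6-dimethyl-7-oxoheptanal, via secondary ozonide 16 (not isolated)
Conditions: O3, CH2Cl2, −78 °C; then PPh3, −78 °C to rt; crude product used directly
Reagents that add atoms: ozone, [O-][O+]=O
Why: Ozonolysis with reductive work-up cleaves the only remaining alkene, C9=C15, to the C9 aldehyde and the C15 aryl ketone, the nitro-deactivated arene being inert to ozone at −78 °C.

Step 12
Reactants: 17 (2R,3R,4S,6S)-7-(2,5-dimethoxy-3-nitrophenyl)-3,4-dimethoxy-2,6-dimethyl-7-oxoheptanal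
Product: 18 ethyl (2E,4S,5R,6S,8S)-9-(2,5-dimethoxy-3-nitrophenyl)-5,6-dimethoxy-2,4,8-trimethyl-9-oxonon-2-enoate
Conditions: Ph3P=C(CH3)CO2Et, CH2Cl2, rt to 40 °C
Reagents that add atoms: ethyl 2-(triphenylphosphoranylidene)propanoate, CCOC(=O)C(C)=P(c1ccccc1)(c1ccccc1)c1ccccc1
Why: The stabilised Wittig ylide reacts with the aldehyde but not with the hindered aryl ketone and should give the E-trisubstituted C8=C9 enoate under neutral conditions that do not epimerise C10 or C14.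

Step 13
Reactants: 18 ethyl (2E,4S,5R,6S,8S)-9-(2,5-dimethoxy-3-nitrophenyl)-5,6-dimethoxy-2,4,8-trimethyl-9-oxonon-2-enoate
Product: 19 ethyl (2E,4S,5R,6S,8S,9R)-9-(2,5-dimethoxy-3-nitrophenyl)-9-hydroxy-5,6-dimethoxy-2,4,8-trimethylnon-2-enoate
Conditions: 2-methyl-CBS-oxazaborolidine (enantiomer chosen for the 15R configuration), BH3·SMe2, THF, −30 °C; MeOH quench
Reagents that add atoms: none
Why: Corey–Bakshi–Shibata reduction treats the arene as the large and the branched alkyl chain as the small ketone substituent, so the chosen oxazaborolidine enantiomer should deliver hydride to the face giving the 15R carbinol (syn to the C14 methyl) under reagent control against the Felkin preference, while borane at low temperature spares the enoate and the nitro group.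

Step 14
Reactants: 19 ethyl (2E,4S,5R,6S,8S,9R)-9-(2,5-dimethoxy-3-nitrophenyl)-9-hydroxy-5,6-dimethoxy-2,4,8-trimethylnon-2-enoate
Product: 20 ethyl (2E,4S,5R,6S,8S,9R)-9-{[tert-butyl(dimethyl)silyl]oxy}-9-(2,5-dimethoxy-3-nitrophenyl)-5,6-dimethoxy-2,4,8-trimethylnon-2-enoate
Conditions: TBSOTf, 2,6-lutidine, CH2Cl2, −78 to 0 °C
Reagents that add atoms: tert-butyldimethylsilyl trifluoromethanesulfonate, CC(C)(C)[Si](C)(C)OS(=O)(=O)C(F)(F)F
Why: Silylation with the silyl triflate protects the hindered benzylic C15 hydroxyl as an ether that should survive every step up to the final fluoride treatment.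

Step 15
Reactants: 20 ethyl (2E,4S,5R,6S,8S,9R)-9-{[tert-butyl(dimethyl)silyl]oxy}-9-(2,5-dimethoxy-3-nitrophenyl)-5,6-dimethoxy-2,4,8-trimethylnon-2-enoate
Product: 21 (2E,4S,5R,6S,8S,9R)-9-{[tert-butyl(dimethyl)silyl]oxy}-9-(2,5-dimethoxy-3-nitrophenyl)-5,6-dimethoxy-2,4,8-trimethylnon-2-en-1-ol
Conditions: i-Bu2AlH, CH2Cl2, −78 °C; Rochelle salt work-up
Reagents that add atoms: none
Why: 1,2-Reduction of the enoate by the aluminium hydride at −78 °C should give the allylic alcohol without touching silyl ether, methyl ethers or nitro group.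

Step 16
Reactants: 21 (2E,4S,5R,6S,8S,9R)-9-{[tert-butyl(dimethyl)silyl]oxy}-9-(2,5-dimethoxy-3-nitrophenyl)-5,6-dimethoxy-2,4,8-trimethylnon-2-en-1-ol
Product: 22 (2E,4S,5R,6S,8S,9R)-9-{[tert-butyl(dimethyl)silyl]oxy}-9-(2,5-dimethoxy-3-nitrophenyl)-5,6-dimethoxy-2,4,8-trimethylnon-2-enal
Conditions: Dess–Martin periodinane, NaHCO3, CH2Cl2, 0 °C to rt
Reagents that add atoms: none
Why: Dess–Martin oxidation of the allylic alcohol should stop at the E-enal (C7) without alkene isomerisation.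

Step 17
Reactants: 22 (2E,4S,5R,6S,8S,9R)-9-{[tert-butyl(dimethyl)silyl]oxy}-9-(2,5-dimethoxy-3-nitrophenyl)-5,6-dimethoxy-2,4,8-trimethylnon-2-enal; 23 1-[(4R)-4-benzyl-2-sulfanylidene-1,3-thiazolidin-3-yl]propan-1-one
Product: 24 (2R,3R,4E,6S,7R,8S,10S,11R)-1-[(4R)-4-benzyl-2-sulfanylidene-1,3-thiazolidin-3-yl]-11-{[tert-butyl(dimethyl)silyl]oxy}-11-(2,5-dimethoxy-3-nitrophenyl)-3-hydroxy-7,8-dimethoxy-2,4,6,10-tetramethylundec-4-en-1-one
Conditions: 23, TiCl4, i-Pr2NEt, N-methyl-2-pyrrolidinone, CH2Cl2, 0 °C; then 22, −78 to 0 °C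
Reagents that add atoms: none
Why: In this Crimmins aldol the chlorotitanium Z-enolate adds to the enal through a non-chelated Zimmerman–Traxler transition state in which the (R)-benzyl auxiliary shields one enolate face, so C6 and C7 should form syn in the configuration that becomes 6S,7R once C5 is an alkene carbon.

Step 18
Reactants: 24 (2R,3R,4E,6S,7R,8S,10S,11R)-1-[(4R)-4-benzyl-2-sulfanylidene-1,3-thiazolidin-3-yl]-11-{[tert-butyl(dimethyl)silyl]oxy}-11-(2,5-dimethoxy-3-nitrophenyl)-3-hydroxy-7,8-dimethoxy-2,4,6,10-tetramethylundec-4-en-1-one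
Product: 25 (2R,3R,4E,6S,7R,8S,10S,11R)-1-[(4R)-4-benzyl-2-sulfanylidene-1,3-thiazolidin-3-yl]-11-{[tert-butyl(dimethyl)silyl]oxy}-11-(2,5-dimethoxy-3-nitrophenyl)-7,8-dimethoxy-2,4,6,10-tetramethyl-3-[(triethylsilyl)oxy]undec-4-en-1-one
Conditions: TESOTf, 2,6-lutidine, CH2Cl2, −78 °C
Reagents that add atoms: triethylsilyl trifluoromethanesulfonate, CC[Si](CC)(CC)OS(=O)(=O)C(F)(F)F
Why: Silylation gives a C7 triethylsilyl ether that blocks retro-aldol cleavage and is more labile than the C15 tert-butyldimethylsilyl ether, for selective release later.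

Step 19
Reactants: 25 (2R,3R,4E,6S,7R,8S,10S,11R)-1-[(4R)-4-benzyl-2-sulfanylidene-1,3-thiazolidin-3-yl]-11-{[tert-butyl(dimethyl)silyl]oxy}-11-(2,5-dimethoxy-3-nitrophenyl)-7,8-dimethoxy-2,4,6,10-tetramethyl-3-[(triethylsilyl)oxy]undec-4-en-1-one
Product: 26 (2R,3R,4E,6S,7R,8S,10S,11R)-11-{[tert-butyl(dimethyl)silyl]oxy}-11-(2,5-dimethoxy-3-nitrophenyl)-7,8-dimethoxy-2,4,6,10-tetramethyl-3-[(triethylsilyl)oxy]undec-4-enal
Conditions: i-Bu2AlH, CH2Cl2, −78 °C; Rochelle salt work-up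
Reagents that add atoms: none
Why: N-Acyl thiazolidinethiones are reduced by the aluminium hydride to a stable tetrahedral adduct that collapses to the aldehyde only on work-up, so the C5 aldehyde should form without over-reduction or epimerisation at C6.

Step 20
Reactants: 26 (2R,3R,4E,6S,7R,8S,10S,11R)-11-{[tert-butyl(dimethyl)silyl]oxy}-11-(2,5-dimethoxy-3-nitrophenyl)-7,8-dimethoxy-2,4,6,10-tetramethyl-3-[(triethylsilyl)oxy]undec-4-enal
Product: 27 methyl (2Z,4S,5R,6E,8S,9R,10S,12S,13R)-13-{[tert-butyl(dimethyl)silyl]oxy}-13-(2,5-dimethoxy-3-nitrophenyl)-9,10-dimethoxy-4,6,8,12-tetramethyl-5-[(triethylsilyl)oxy]trideca-2,6-dienoate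
Conditions: (CF3CH2O)2P(O)CH2CO2Me, KN(SiMe3)2, 18-crown-6, THF, −78 °C
Reagents that add atoms: methyl 2-[bis(2,2,2-trifluoroethoxy)phosphoryl]acetate, COC(=O)CP(=O)(OCC(F)(F)F)OCC(F)(F)F
Why: Still–Gennari olefination with the electron-poor phosphonate under dissociating conditions eliminates under kinetic control and should give the Z C4=C5 enoate.

Step 21
Reactants: 27 methyl (2Z,4S,5R,6E,8S,9R,10S,12S,13R)-13-{[tert-butyl(dimethyl)silyl]oxy}-13-(2,5-dimethoxy-3-nitrophenyl)-9,10-dimethoxy-4,6,8,12-tetramethyl-5-[(triethylsilyl)oxy]trideca-2,6-dienoate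
Product: 28 (2Z,4S,5R,6E,8S,9R,10S,12S,13R)-13-{[tert-butyl(dimethyl)silyl]oxy}-13-(2,5-dimethoxy-3-nitrophenyl)-9,10-dimethoxy-4,6,8,12-tetramethyl-5-[(triethylsilyl)oxy]trideca-2,6-dien-1-ol
Conditions: i-Bu2AlH, CH2Cl2, −78 °C; Rochelle salt work-up
Reagents that add atoms: none
Why: 1,2-Reduction of the Z-enoate should give the Z-allylic alcohol with the alkene geometry intact.

Step 22
Reactants: 28 (2Z,4S,5R,6E,8S,9R,10S,12S,13R)-13-{[tert-butyl(dimethyl)silyl]oxy}-13-(2,5-dimethoxy-3-nitrophenyl)-9,10-dimethoxy-4,6,8,12-tetramethyl-5-[(triethylsilyl)oxy]trideca-2,6-dien-1-ol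
Product: 29 (2Z,4S,5R,6E,8S,9R,10S,12S,13R)-13-{[tert-butyl(dimethyl)silyl]oxy}-13-(2,5-dimethoxy-3-nitrophenyl)-9,10-dimethoxy-4,6,8,12-tetramethyl-5-[(triethylsilyl)oxy]trideca-2,6-dienal
Conditions: Dess–Martin periodinane, NaHCO3, CH2Cl2, 0 °C; used directly
Reagents that add atoms: none
Why: Buffered Dess–Martin oxidation is mild enough to give the Z-enal without Z to E isomerisation when the product is used at once.

Step 23
Reactants: 29 (2Z,4S,5R,6E,8S,9R,10S,12S,13R)-13-{[tert-butyl(dimethyl)silyl]oxy}-13-(2,5-dimethoxy-3-nitrophenyl)-9,10-dimethoxy-4,6,8,12-tetramethyl-5-[(triethylsilyl)oxy]trideca-2,6-dienal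
Product: 30 ethyl (2E,4Z,6S,7R,8E,10S,11R,12S,14S,15R)-15-{[tert-butyl(dimethyl)silyl]oxy}-15-(2,5-dimethoxy-3-nitrophenyl)-11,12-dimethoxy-2,6,8,10,14-pentamethyl-7-[(triethylsilyl)oxy]pentadeca-2,4,8-trienoate
Conditions: Ph3P=C(CH3)CO2Et, CH2Cl2, rt
Reagents that add atoms: ethyl 2-(triphenylphosphoranylidene)propanoate, CCOC(=O)C(C)=P(c1ccccc1)(c1ccccc1)c1ccccc1
Why: Wittig olefination with the stabilised ylide should form the E C2=C3 bond while the neutral conditions keep the 4Z geometry.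

Step 24
Reactants: 30 ethyl (2E,4Z,6S,7R,8E,10S,11R,12S,14S,15R)-15-{[tert-butyl(dimethyl)silyl]oxy}-15-(2,5-dimethoxy-3-nitrophenyl)-11,12-dimethoxy-2,6,8,10,14-pentamethyl-7-[(triethylsilyl)oxy]pentadeca-2,4,8-trienoate
Product: 31 ethyl (2E,4Z,6S,7R,8E,10S,11R,12S,14S,15R)-15-(3-amino-2,5-dimethoxyphenyl)-15-{[tert-butyl(dimethyl)silyl]oxy}-11,12-dimethoxy-2,6,8,10,14-pentamethyl-7-[(triethylsilyl)oxy]pentadeca-2,4,8-trienoate
Conditions: Fe powder, NH4Cl, EtOH/H2O, 60 °C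
Reagents that add atoms: none
Why: Béchamp-type reduction with iron in buffered aqueous ethanol converts the nitroarene into the aniline by electron transfer and should spare the triene, the ester and both silyl ethers.

Step 25
Reactants: 31 ethyl (2E,4Z,6S,7R,8E,10S,11R,12S,14S,15R)-15-(3-amino-2,5-dimethoxyphenyl)-15-{[tert-butyl(dimethyl)silyl]oxy}-11,12-dimethoxy-2,6,8,10,14-pentamethyl-7-[(triethylsilyl)oxy]pentadeca-2,4,8-trienoate
Product: 32 (2E,4Z,6S,7R,8E,10S,11R,12S,14S,15R)-15-(3-amino-2,5-dimethoxyphenyl)-15-{[tert-butyl(dimethyl)silyl]oxy}-11,12-dimethoxy-2,6,8,10,14-pentamethyl-7-[(triethylsilyl)oxy]pentadeca-2,4,8-trienoic acid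
Conditions: LiOH, THF/MeOH/H2O, rt to 40 °C; then dilute HCl to pH 5 at 0 °C
Reagents that add atoms: lithium hydroxide, [Li+].[OH-]
Why: Saponification of the ethyl ester by hydroxide should release the dienoic acid while the secondary silyl ethers tolerate the mildly basic medium and the brief buffered acidification.

Step 26
Reactants: 32 (2E,4Z,6S,7R,8E,10S,11R,12S,14S,15R)-15-(3-amino-2,5-dimethoxyphenyl)-15-{[tert-butyl(dimethyl)silyl]oxy}-11,12-dimethoxy-2,6,8,10,14-pentamethyl-7-[(triethylsilyl)oxy]pentadeca-2,4,8-trienoic acid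
Product: 33 19-membered lactam of 32 (aniline N joined to C1; 2E,4Z,8E; 6S,7R,10S,11R,12S,14S,15R; 7-O-triethylsilyl; 15-O-tert-butyldimethylsilyl; 2,5-dimethoxy-1,3-phenylene bridge)
Conditions: BOP-Cl, i-Pr2NEt, toluene, 85 °C, slow addition at high dilution
Reagents that add atoms: none
Why: Activation of the acid as a mixed phosphinic anhydride and acylation of the aniline under high dilution (macrolactamisation) should close the ansa ring, the only other nucleophiles being silyl-protected.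

Step 27
Reactants: 33 19-membered lactam (7-O-triethylsilyl; 15-O-tert-butyldimethylsilyl)
Product: 34 19-membered lactam with free C7 hydroxyl (15-O-tert-butyldimethylsilyl retained)
Conditions: pyridinium p-toluenesulfonate, MeOH/CH2Cl2, 0 °C
Reagents that add atoms: none
Why: Mild acid-catalysed methanolysis removes the triethylsilyl ether far faster than the hindered benzylic tert-butyldimethylsilyl ether, so only the C7 hydroxyl should be released.

Step 28
Reactants: 34 19-membered lactam with free C7 hydroxyl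
Product: 36 C7 carbamate of 34 (7-O-carbamoyl; 15-O-tert-butyldimethylsilyl), via N-trichloroacetyl carbamate 35 (not isolated)
Conditions: Cl3CC(O)NCO, CH2Cl2, 0 °C; then K2CO3, MeOH, rt
Reagents that add atoms: trichloroacetyl isocyanate, O=C=NC(=O)C(Cl)(Cl)Cl
Why: The acyl isocyanate carbamoylates the only free hydroxyl, and carbonate-mediated methanolysis then removes the trichloroacetyl group to leave the primary carbamate without affecting the anilide or the silyl ether.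

Step 29
Reactants: 36 C7 carbamate (dimethoxyarene; 15-O-tert-butyldimethylsilyl)
Product: 37 15-O-tert-butyldimethylsilyl ether of the target quinone
Conditions: (NH4)2Ce(NO3)6, MeCN/H2O, 0 °C
Reagents that add atoms: water, O
Why: Oxidative demethylation of the para-dimethoxy anilide by tetravalent cerium, with water supplying the carbonyl oxygens, should give the 2-amido-1,4-benzoquinone, and no other electron-rich site is present.

Step 30
Reactants: 37 15-O-tert-butyldimethylsilyl ether of the target quinone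
Product: 38 CNP0557283.1
Conditions: HF (aq. 48%), MeCN, 0 °C to rt
Reagents that add atoms: none
Why: Fluoride-assisted desilylation under acidic conditions should free the C15 hydroxyl while quinone, carbamate, methyl ethers and triene stay intact.

Compound list
1 | 2-bromo-4-methoxy-6-nitrophenol | COc1cc(Br)c(O)c([N+](=O)[O-])c1 | starting material
2 | 1-bromo-2,5-dimethoxy-3-nitrobenzene | COc1cc(Br)c(OC)c([N+](=O)[O-])c1 | intermediate
3 | propyne | CC#C | starting material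
4 | 2,5-dimethoxy-1-nitro-3-(prop-1-yn-1-yl)benzene | CC#Cc1cc(OC)cc([N+](=O)[O-])c1OC | intermediate
5 | tributyl[(1E)-1-(2,5-dimethoxy-3-nitrophenyl)prop-1-en-1-yl]stannane | C/C=C(/[Sn](CCCC)(CCCC)CCCC)c1cc(OC)cc([N+](=O)[O-])c1OC | intermediate
6 | ethyl (2Z)-3-iodoprop-2-enoate | CCOC(=O)/C=C\I | starting material
7 | (2Z)-3-iodoprop-2-en-1-ol | OC/C=C\I | intermediate
8 | (2Z,4Z)-4-(2,5-dimethoxy-3-nitrophenyl)hexa-2,4-dien-1-ol | OC/C=C\C(=C\C)c1cc(OC)cc([N+](=O)[O-])c1OC | intermediate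
9 | 1,1-diiodoethane | CC(I)I | starting material
10 | {(1R,2S,3S)-2-[(1Z)-1-(2,5-dimethoxy-3-nitrophenyl)prop-1-en-1-yl]-3-methylcyclopropyl}methanol | C[C@@H]1[C@@H](CO)[C@H]1/C(=C/C)c1cc(OC)cc([N+](=O)[O-])c1OC | intermediate
11 | (1R,2S,3S)-2-[(1Z)-1-(2,5-dimethoxy-3-nitrophenyl)prop-1-en-1-yl]-3-methylcyclopropane-1-carbaldehyde | C[C@@H]1[C@@H](C=O)[C@H]1/C(=C/C)c1cc(OC)cc([N+](=O)[O-])c1OC | intermediate
12 | 1-{(1Z)-1-[(1S,2R,3R)-2-ethenyl-3-methylcyclopropyl]prop-1-en-1-yl}-2,5-dimethoxy-3-nitrobenzene (cis-divinylcyclopropane) | C[C@@H]1[C@@H](C=C)[C@H]1/C(=C/C)c1cc(OC)cc([N+](=O)[O-])c1OC | intermediate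
13 | 1-[(3R,7S)-3,7-dimethylcyclohepta-1,4-dien-1-yl]-2,5-dimethoxy-3-nitrobenzene | C[C@@H]1C=CC[C@H](C)C(c2cc(OC)cc([N+](=O)[O-])c2OC)=C1 | intermediate
14 | (1S,2R,3S,6S)-5-(2,5-dimethoxy-3-nitrophenyl)-3,6-dimethylcyclohept-4-ene-1,2-diol | C[C@@H]1[C@@H](O)[C@@H](O)C[C@H](C)C(c2cc(OC)cc([N+](=O)[O-])c2OC)=C1 | intermediate
15 | 1-[(3S,4R,5S,7S)-4,5-dimethoxy-3,7-dimethylcyclohept-1-en-1-yl]-2,5-dimethoxy-3-nitrobenzene | C[C@@H]1[C@@H](OC)[C@@H](OC)C[C@H](C)C(c2cc(OC)cc([N+](=O)[O-])c2OC)=C1 | intermediate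
16 | (2S,4S,5R,6R)-1-(2,5-dimethoxy-3-nitrophenyl)-4,5-dimethoxy-2,6-dimethyl-8,9,10-trioxabicyclo[5.2.1]decane (secondary ozonide across C9 and C15, bridgeheads as formed) | C[C@@H]1[C@@H](OC)[C@@H](OC)C[C@H](C)C2(c3cc(OC)cc([N+](=O)[O-])c3OC)OOC1O2 | intermediate
17 | (2R,3R,4S,6S)-7-(2,5-dimethoxy-3-nitrophenyl)-3,4-dimethoxy-2,6-dimethyl-7-oxoheptanal | C[C@@H](C=O)[C@@H](OC)[C@@H](OC)C[C@H](C)C(=O)c1cc(OC)cc([N+](=O)[O-])c1OC | intermediate
18 | ethyl (2E,4S,5R,6S,8S)-9-(2,5-dimethoxy-3-nitrophenyl)-5,6-dimethoxy-2,4,8-trimethyl-9-oxonon-2-enoate | CCOC(=O)/C(C)=C/[C@H](C)[C@@H](OC)[C@@H](OC)C[C@H](C)C(=O)c1cc(OC)cc([N+](=O)[O-])c1OC | intermediate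
19 | ethyl (2E,4S,5R,6S,8S,9R)-9-(2,5-dimethoxy-3-nitrophenyl)-9-hydroxy-5,6-dimethoxy-2,4,8-trimethylnon-2-enoate | CCOC(=O)/C(C)=C/[C@H](C)[C@@H](OC)[C@@H](OC)C[C@H](C)[C@@H](O)c1cc(OC)cc([N+](=O)[O-])c1OC | intermediate
20 | ethyl (2E,4S,5R,6S,8S,9R)-9-{[tert-butyl(dimethyl)silyl]oxy}-9-(2,5-dimethoxy-3-nitrophenyl)-5,6-dimethoxy-2,4,8-trimethylnon-2-enoate | CCOC(=O)/C(C)=C/[C@H](C)[C@@H](OC)[C@@H](OC)C[C@H](C)[C@@H](O[Si](C)(C)C(C)(C)C)c1cc(OC)cc([N+](=O)[O-])c1OC | intermediate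
21 | (2E,4S,5R,6S,8S,9R)-9-{[tert-butyl(dimethyl)silyl]oxy}-9-(2,5-dimethoxy-3-nitrophenyl)-5,6-dimethoxy-2,4,8-trimethylnon-2-en-1-ol | OC/C(C)=C/[C@H](C)[C@@H](OC)[C@@H](OC)C[C@H](C)[C@@H](O[Si](C)(C)C(C)(C)C)c1cc(OC)cc([N+](=O)[O-])c1OC | intermediate
22 | (2E,4S,5R,6S,8S,9R)-9-{[tert-butyl(dimethyl)silyl]oxy}-9-(2,5-dimethoxy-3-nitrophenyl)-5,6-dimethoxy-2,4,8-trimethylnon-2-enal | O=C/C(C)=C/[C@H](C)[C@@H](OC)[C@@H](OC)C[C@H](C)[C@@H](O[Si](C)(C)C(C)(C)C)c1cc(OC)cc([N+](=O)[O-])c1OC | intermediate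
23 | 1-[(4R)-4-benzyl-2-sulfanylidene-1,3-thiazolidin-3-yl]propan-1-one | CCC(=O)N1[C@H](Cc2ccccc2)CSC1=S | starting material
24 | (2R,3R,4E,6S,7R,8S,10S,11R)-1-[(4R)-4-benzyl-2-sulfanylidene-1,3-thiazolidin-3-yl]-11-{[tert-butyl(dimethyl)silyl]oxy}-11-(2,5-dimethoxy-3-nitrophenyl)-3-hydroxy-7,8-dimethoxy-2,4,6,10-tetramethylundec-4-en-1-one | C[C@@H](C(=O)N1[C@H](Cc2ccccc2)CSC1=S)[C@@H](O)/C(C)=C/[C@H](C)[C@@H](OC)[C@@H](OC)C[C@H](C)[C@@H](O[Si](C)(C)C(C)(C)C)c1cc(OC)cc([N+](=O)[O-])c1OC | intermediate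
25 | 3-O-triethylsilyl ether of 24 | C[C@@H](C(=O)N1[C@H](Cc2ccccc2)CSC1=S)[C@@H](O[Si](CC)(CC)CC)/C(C)=C/[C@H](C)[C@@H](OC)[C@@H](OC)C[C@H](C)[C@@H](O[Si](C)(C)C(C)(C)C)c1cc(OC)cc([N+](=O)[O-])c1OC | intermediate
26 | (2R,3R,4E,6S,7R,8S,10S,11R)-11-{[tert-butyl(dimethyl)silyl]oxy}-11-(2,5-dimethoxy-3-nitrophenyl)-7,8-dimethoxy-2,4,6,10-tetramethyl-3-[(triethylsilyl)oxy]undec-4-enal | C[C@@H](C=O)[C@@H](O[Si](CC)(CC)CC)/C(C)=C/[C@H](C)[C@@H](OC)[C@@H](OC)C[C@H](C)[C@@H](O[Si](C)(C)C(C)(C)C)c1cc(OC)cc([N+](=O)[O-])c1OC | intermediate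
27 | methyl (2Z,4S,5R,6E,8S,9R,10S,12S,13R)-13-{[tert-butyl(dimethyl)silyl]oxy}-13-(2,5-dimethoxy-3-nitrophenyl)-9,10-dimethoxy-4,6,8,12-tetramethyl-5-[(triethylsilyl)oxy]trideca-2,6-dienoate | COC(=O)/C=C\[C@H](C)[C@@H](O[Si](CC)(CC)CC)/C(C)=C/[C@H](C)[C@@H](OC)[C@@H](OC)C[C@H](C)[C@@H](O[Si](C)(C)C(C)(C)C)c1cc(OC)cc([N+](=O)[O-])c1OC | intermediate
28 | (2Z,4S,5R,6E,8S,9R,10S,12S,13R)-13-{[tert-butyl(dimethyl)silyl]oxy}-13-(2,5-dimethoxy-3-nitrophenyl)-9,10-dimethoxy-4,6,8,12-tetramethyl-5-[(triethylsilyl)oxy]trideca-2,6-dien-1-ol | OC/C=C\[C@H](C)[C@@H](O[Si](CC)(CC)CC)/C(C)=C/[C@H](C)[C@@H](OC)[C@@H](OC)C[C@H](C)[C@@H](O[Si](C)(C)C(C)(C)C)c1cc(OC)cc([N+](=O)[O-])c1OC | intermediate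
29 | (2Z,4S,5R,6E,8S,9R,10S,12S,13R)-13-{[tert-butyl(dimethyl)silyl]oxy}-13-(2,5-dimethoxy-3-nitrophenyl)-9,10-dimethoxy-4,6,8,12-tetramethyl-5-[(triethylsilyl)oxy]trideca-2,6-dienal | O=C/C=C\[C@H](C)[C@@H](O[Si](CC)(CC)CC)/C(C)=C/[C@H](C)[C@@H](OC)[C@@H](OC)C[C@H](C)[C@@H](O[Si](C)(C)C(C)(C)C)c1cc(OC)cc([N+](=O)[O-])c1OC | intermediate
30 | ethyl (2E,4Z,6S,7R,8E,10S,11R,12S,14S,15R)-15-{[tert-butyl(dimethyl)silyl]oxy}-15-(2,5-dimethoxy-3-nitrophenyl)-11,12-dimethoxy-2,6,8,10,14-pentamethyl-7-[(triethylsilyl)oxy]pentadeca-2,4,8-trienoate | CCOC(=O)/C(C)=C/C=C\[C@H](C)[C@@H](O[Si](CC)(CC)CC)/C(C)=C/[C@H](C)[C@@H](OC)[C@@H](OC)C[C@H](C)[C@@H](O[Si](C)(C)C(C)(C)C)c1cc(OC)cc([N+](=O)[O-])c1OC | intermediate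
31 | ethyl (2E,4Z,6S,7R,8E,10S,11R,12S,14S,15R)-15-(3-amino-2,5-dimethoxyphenyl)-15-{[tert-butyl(dimethyl)silyl]oxy}-11,12-dimethoxy-2,6,8,10,14-pentamethyl-7-[(triethylsilyl)oxy]pentadeca-2,4,8-trienoate | CCOC(=O)/C(C)=C/C=C\[C@H](C)[C@@H](O[Si](CC)(CC)CC)/C(C)=C/[C@H](C)[C@@H](OC)[C@@H](OC)C[C@H](C)[C@@H](O[Si](C)(C)C(C)(C)C)c1cc(OC)cc(N)c1OC | intermediate
32 | (2E,4Z,6S,7R,8E,10S,11R,12S,14S,15R)-15-(3-amino-2,5-dimethoxyphenyl)-15-{[tert-butyl(dimethyl)silyl]oxy}-11,12-dimethoxy-2,6,8,10,14-pentamethyl-7-[(triethylsilyl)oxy]pentadeca-2,4,8-trienoic acid | OC(=O)/C(C)=C/C=C\[C@H](C)[C@@H](O[Si](CC)(CC)CC)/C(C)=C/[C@H](C)[C@@H](OC)[C@@H](OC)C[C@H](C)[C@@H](O[Si](C)(C)C(C)(C)C)c1cc(OC)cc(N)c1OC | intermediate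
33 | 19-membered lactam of 32 (N–C1 amide; 2E,4Z,8E; 6S,7R,10S,11R,12S,14S,15R; 7-O-triethylsilyl; 15-O-tert-butyldimethylsilyl; 2,5-dimethoxy-1,3-phenylene bridge) | CO[C@H]1[C@@H](OC)C[C@H](C)[C@@H](O[Si](C)(C)C(C)(C)C)c2cc(OC)cc(NC(=O)/C(C)=C/C=C\[C@H](C)[C@@H](O[Si](CC)(CC)CC)/C(C)=C/[C@@H]1C)c2OC | intermediate
34 | lactam 33 with free C7 hydroxyl (15-O-tert-butyldimethylsilyl) | CO[C@H]1[C@@H](OC)C[C@H](C)[C@@H](O[Si](C)(C)C(C)(C)C)c2cc(OC)cc(NC(=O)/C(C)=C/C=C\[C@H](C)[C@@H](O)/C(C)=C/[C@@H]1C)c2OC | intermediate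
35 | 7-O-(N-trichloroacetylcarbamoyl) derivative of 34 | CO[C@H]1[C@@H](OC)C[C@H](C)[C@@H](O[Si](C)(C)C(C)(C)C)c2cc(OC)cc(NC(=O)/C(C)=C/C=C\[C@H](C)[C@@H](OC(=O)NC(=O)C(Cl)(Cl)Cl)/C(C)=C/[C@@H]1C)c2OC | intermediate
36 | 7-O-carbamoyl derivative of 34 (dimethoxyarene; 15-O-tert-butyldimethylsilyl) | CO[C@H]1[C@@H](OC)C[C@H](C)[C@@H](O[Si](C)(C)C(C)(C)C)c2cc(OC)cc(NC(=O)/C(C)=C/C=C\[C@H](C)[C@@H](OC(N)=O)/C(C)=C/[C@@H]1C)c2OC | intermediate
37 | 15-O-tert-butyldimethylsilyl ether of the target quinone | CO[C@H]1[C@@H](OC)C[C@H](C)[C@@H](O[Si](C)(C)C(C)(C)C)C2=CC(=O)C=C(NC(=O)/C(C)=C/C=C\[C@H](C)[C@@H](OC(N)=O)/C(C)=C/[C@@H]1C)C2=O | intermediate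
38 | CNP0557283.1 (2E,4Z,8E; 6S,7R,10S,11R,12S,14S,15R; 7-O-carbamoyl, 15-hydroxy, 11,12-dimethoxy ansa quinone lactam) | CO[C@H]1[C@@H](OC)C[C@H](C)[C@@H](O)C2=CC(=O)C=C(NC(=O)/C(C)=C/C=C\[C@H](C)[C@@H](OC(N)=O)/C(C)=C/[C@@H]1C)C2=O | target

Total step count: 30. Longest linear sequence: 29 (steps 1–3 and 5–30; step 4 prepares the side fragment 7).

Steps most likely to fail

Step 8. Under the basic ylide the cis aldehyde 11 may epimerise at C11 or drain into its retro-Claisen isomer before the alkene forms. A trans-dialkenylcyclopropane cannot reach the boat transition state, so the ring would not close. The fallback sets out from 10, avoids the aldehyde by reversing the polarity of the olefination, and returns at 13. Mitsunobu thioetherification of 10 (1-phenyl-1H-tetrazole-5-thiol, PPh3, diisopropyl azodicarboxylate, THF) should give the 1-phenyl-1H-tetrazol-5-yl sulfide of 10 F1. Molybdate-catalysed oxidation ((NH4)6Mo7O24, H2O2, EtOH) should give the 1-phenyl-1H-tetrazol-5-yl sulfone of 10 F2. Julia–Kocienski olefination of F2 with monomeric formaldehyde (KN(SiMe3)2, THF, −78 °C to rt) should then give 12, which rearranges to 13 as in the main route. The carbanion sits on the exocyclic carbon, so no ring stereocentre is at risk.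

Step 9. Osmylation may attack the trisubstituted C9=C15 alkene in competition with, or in preference to, C11=C12. The fallback sets out from 13 and returns at 17; it uses the C9=C15 diol as the masked form of the later cleavage.
- Osmylation (OsO4 cat., 4-methylmorpholine N-oxide) at C9=C15 should give the 1-aryl-3,7-dimethylcyclohept-4-ene-1,2-diol F3.
- 2,2-Dimethoxypropane with pyridinium p-toluenesulfonate should protect it as the acetonide F4.
- A second osmylation of C11=C12, anti to the C10 methyl, should give the acetonide diol F5.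
- NaH/MeI should give the acetonide dimethyl ether F6.
- Aqueous acetic acid should release the 4,5-dimethoxy-1-aryl-3,7-dimethylcycloheptane-1,2-diol F7.
- Glycol cleavage with NaIO4 (THF/H2O) should deliver 17.

Step 13. Reagent control may be too weak in this mismatched reduction, leaving the Felkin 15S epimer as a major product. The fallback sets out from 18 and returns at 19. Substrate-controlled reduction (NaBH4, CeCl3·7H2O, MeOH, −40 °C) should give mainly the 15S alcohol F8. Mitsunobu inversion (4-nitrobenzoic acid, PPh3, diisopropyl azodicarboxylate) should give the 15R 4-nitrobenzoate F9. Ethanolysis (K2CO3, EtOH) should then give 19.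

Further compounds
F1 | step 8 | 5-[({(1R,2S,3S)-2-[(1Z)-1-(2,5-dimethoxy-3-nitrophenyl)prop-1-en-1-yl]-3-methylcyclopropyl}methyl)sulfanyl]-1-phenyl-1H-tetrazole | C[C@@H]1[C@@H](CSc2nnnn2-c2ccccc2)[C@H]1/C(=C/C)c1cc(OC)cc([N+](=O)[O-])c1OC
F2 | step 8 | 5-[({(1R,2S,3S)-2-[(1Z)-1-(2,5-dimethoxy-3-nitrophenyl)prop-1-en-1-yl]-3-methylcyclopropyl}methyl)sulfonyl]-1-phenyl-1H-tetrazole | C[C@@H]1[C@@H](CS(=O)(=O)c2nnnn2-c2ccccc2)[C@H]1/C(=C/C)c1cc(OC)cc([N+](=O)[O-])c1OC
F3 | step 9 | 1-(2,5-dimethoxy-3-nitrophenyl)-3,7-dimethylcyclohept-4-ene-1,2-diol (cis-diol anti to both methyls) | C[C@@H]1C=CC[C@H](C)[C@](O)(c2cc(OC)cc([N+](=O)[O-])c2OC)[C@H]1O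
F4 | step 9 | acetonide of F3 | C[C@@H]1C=CC[C@H](C)[C@@]2(c3cc(OC)cc([N+](=O)[O-])c3OC)OC(C)(C)O[C@@H]12
F5 | step 9 | C11,C12-cis-diol of F4 (hydroxyls anti to the methyls) | C[C@@H]1[C@@H](O)[C@@H](O)C[C@H](C)[C@@]2(c3cc(OC)cc([N+](=O)[O-])c3OC)OC(C)(C)O[C@@H]12
F6 | step 9 | C11,C12-dimethyl ether of F5 | C[C@@H]1[C@@H](OC)[C@@H](OC)C[C@H](C)[C@@]2(c3cc(OC)cc([N+](=O)[O-])c3OC)OC(C)(C)O[C@@H]12
F7 | step 9 | 1-(2,5-dimethoxy-3-nitrophenyl)-4,5-dimethoxy-3,7-dimethylcycloheptane-1,2-diol | C[C@@H]1[C@@H](OC)[C@@H](OC)C[C@H](C)[C@](O)(c2cc(OC)cc([N+](=O)[O-])c2OC)[C@H]1O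
F8 | step 13 | ethyl (2E,4S,5R,6S,8S,9S)-9-(2,5-dimethoxy-3-nitrophenyl)-9-hydroxy-5,6-dimethoxy-2,4,8-trimethylnon-2-enoate | CCOC(=O)/C(C)=C/[C@H](C)[C@@H](OC)[C@@H](OC)C[C@H](C)[C@H](O)c1cc(OC)cc([N+](=O)[O-])c1OC
F9 | step 13 | 9-O-(4-nitrobenzoyl) derivative of 19 (9R) | CCOC(=O)/C(C)=C/[C@H](C)[C@@H](OC)[C@@H](OC)C[C@H](C)[C@@H](OC(=O)c1ccc(cc1)[N+](=O)[O-])c1cc(OC)cc([N+](=O)[O-])c1OC
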